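**Retrosynthetic overview**
- The target is reached from 7‑[5‑(benzyloxy)‑4‑methoxy‑2‑methylnaphthalen‑1‑yl]‑1,3‑dimethyl‑6‑(methylsulfanyl)isoquinolin‑8‑ol by Raney Ni removal of the C6 sulfur group and hydrogenolysis of the benzyl ether.
- Key disconnection: the carbocycle of the isoquinoline (C5–C8) is cut at C7–C8, C5–C6 and C8–C8a into a (2,6‑dimethylpyridin‑4‑yl) diazomethyl ketone and a naphthyl alkynyl methyl sulfide (Danheiser benzannulation).
- Feature used: in the pyridine ring (C1, N2, C3, C4, C4a, C8a; methyl groups on C1 and C3), cutting C8–C8a leaves a 2,6‑dimethylpyridin‑4‑yl group whose two ortho carbons (C4 and C8a) are equivalent. Closure can therefore only give the 1,3‑dimethylisoquinoline with OH at C8 and the naphthalene at C7.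
- The alkynyl sulfide comes from a 1‑bromonaphthalene (Sonogashira coupling, then silicon‑to‑sulfur exchange at the alkyne terminus). The bromide comes from 8‑(benzyloxy)‑3‑methylnaphthalen‑1‑ol, itself made from 3‑(benzyloxy)benzyne and acetylacetone (acyl‑alkylation, then aldol).
- Ring order: the pyridine ring is bought, the second naphthalene ring is closed in step 5, and the isoquinoline carbocycle is closed last, in step 10.

Key step: step 10

Assumption: the SMILES carries no descriptor for the C7–C1' biaryl axis, so the route is drawn to the constitution and would give the atropisomers as a racemate; the single atropisomer would be taken from 28 (or 27) by chromatography on a chiral phase.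

**Route**

Step 1
Reactants: 1 2,6‑dimethylpyridine‑4‑carboxylic acid
Product: 3 2‑diazo‑1‑(2,6‑dimethylpyridin‑4‑yl)ethan‑1‑one, via acid chloride hydrochloride 2 (not isolated)
Conditions: (COCl)2, cat. DMF, CH2Cl2, 0 °C → rt; evaporate; CH2N2 (Et2O), Et3N, THF, 0 °C
Reagents that add atoms: diazomethane, C=[N+]=[N-]
Why: Acylation of diazomethane by an aroyl chloride (first stage of the Arndt–Eistert sequence, Newman–Beal variant with Et3N as HCl scavenger) is general for acid chlorides without alpha hydrogens, and the hindered lutidine nitrogen should stay unacylated.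

Step 2
Reactants: 4 3‑(benzyloxy)phenol
Product: 5 3‑(benzyloxy)phenyl N‑(propan‑2‑yl)carbamate
Conditions: i‑PrNCO, cat. Et3N, CH2Cl2, rt
Reagents that add atoms: isopropyl isocyanate, CC(C)N=C=O
Why: Base‑catalysed addition of the phenol to the isocyanate (carbamoylation) installs an ortho‑directing group that can later be removed under mild base.

Step 3
Reactants: 5 3‑(benzyloxy)phenyl N‑(propan‑2‑yl)carbamate
Product: 9 3‑(benzyloxy)‑2‑(trimethylsilyl)phenyl N‑(propan‑2‑yl)carbamate, via N‑silyl carbamate 6 (not isolated), via aryllithium 7 (not isolated), via doubly silylated carbamate 8 (not isolated)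
Conditions: TBSOTf, TMEDA, Et2O, 0 °C → rt; n‑BuLi, TMEDA, −78 °C; TMSCl, −78 °C → rt; aq. NaHSO4
Reagents that add atoms: chlorotrimethylsilane, C[Si](C)(C)Cl
Why: Directed ortho‑metalation: after N‑silylation in the flask, the carbamate and the benzyloxy group together direct n‑BuLi to the carbon between them, TMSCl traps the aryllithium, and acidic work‑up removes the N‑silyl group.

Step 4
Reactants: 9 3‑(benzyloxy)‑2‑(trimethylsilyl)phenyl N‑(propan‑2‑yl)carbamate
Product: 11 3‑(benzyloxy)‑2‑(trimethylsilyl)phenyl trifluoromethanesulfonate, via silyl phenol 10 (not isolated)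
Conditions: Et2NH, DBU, MeCN, 40 °C; then PhNTf2, rt
Reagents that add atoms: N‑phenyl‑bis(trifluoromethanesulfonimide), O=S(=O)(N(c1ccccc1)S(=O)(=O)C(F)(F)F)C(F)(F)F
Why: DBU‑induced E1cB cleavage of the N‑monosubstituted carbamate (the isocyanate is scavenged by Et2NH) frees the phenoxide, which PhNTf2 triflates in the same flask to the ortho‑silylaryl triflate aryne precursor.

Step 5
Reactants: 11 3‑(benzyloxy)‑2‑(trimethylsilyl)phenyl trifluoromethanesulfonate; 12 acetylacetone (pentane‑2,4‑dione, in excess)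
Product: 15 8‑(benzyloxy)‑3‑methylnaphthalen‑1‑ol, via benzyloxybenzyne 13 (not isolated), via aryl diketone 14 (not isolated)
Conditions: CsF, MeCN, 60 °C; then DBU, 80 °C
Reagents that add atoms: none
Why: Fluoride‑induced 1,2‑elimination gives the 3‑alkoxyaryne, which the acetylacetone enolate attacks at the carbon remote from the benzyloxy group with transfer of an acetyl group to the neighbouring carbon (aryne acyl‑alkylation); the aryl methyl ketone enolate of 14 then closes onto the more electrophilic aliphatic ketone (intramolecular aldol condensation) and the ring aromatises to the 1‑naphthol, with its OH peri to the benzyloxy group.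

Step 6
Reactants: 15 8‑(benzyloxy)‑3‑methylnaphthalen‑1‑ol
Product: 16 8‑(benzyloxy)‑1‑methoxy‑3‑methylnaphthalene
Conditions: MeI, K2CO3, DMF, rt
Reagents that add atoms: iodomethane, CI
Why: Williamson O‑methylation of the naphthoxide should proceed cleanly, since no other acidic site is present.

Step 7
Reactants: 16 8‑(benzyloxy)‑1‑methoxy‑3‑methylnaphthalene
Product: 17 5‑(benzyloxy)‑1‑bromo‑4‑methoxy‑2‑methylnaphthalene
Conditions: NBS, MeCN, 0 °C, dark
Reagents that add atoms: N‑bromosuccinimide, O=C1CCC(=O)N1Br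
Why: Electrophilic aromatic bromination is expected at the alpha position that is para to the methoxy group and ortho to the methyl group, which is more activated than the alpha position para to the benzyloxy group on the ring without the methyl group (compare the 1‑bromination of 2‑methylnaphthalene).

Step 8
Reactants: 17 5‑(benzyloxy)‑1‑bromo‑4‑methoxy‑2‑methylnaphthalene; 18 ethynyltrimethylsilane
Product: 19 {[5‑(benzyloxy)‑4‑methoxy‑2‑methylnaphthalen‑1‑yl]ethynyl}trimethylsilane
Conditions: Pd(PhCN)2Cl2, P(t‑Bu)3, CuI, i‑Pr2NH, dioxane, rt → 50 °C (sealed)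
Reagents that add atoms: none
Why: Sonogashira coupling; the bulky, electron‑rich phosphine should allow oxidative addition of the hindered, electron‑rich aryl bromide under mild conditions.

Step 9
Reactants: 19 {[5‑(benzyloxy)‑4‑methoxy‑2‑methylnaphthalen‑1‑yl]ethynyl}trimethylsilane
Product: 21 5‑(benzyloxy)‑4‑methoxy‑2‑methyl‑1‑[(methylsulfanyl)ethynyl]naphthalene, via lithium acetylide 20 (not isolated)
Conditions: MeLi·LiBr, THF, 0 °C → rt; then MeSSO2Me, −78 °C → rt
Reagents that add atoms: S‑methyl methanethiosulfonate, CSS(C)(=O)=O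
Why: Methyllithium attacks silicon and releases the lithium acetylide (desilylative lithiation of an alkynylsilane), which is sulfenylated at the sulfenyl sulfur of the thiosulfonate with loss of methanesulfinate.

Step 10
Reactants: 3 2‑diazo‑1‑(2,6‑dimethylpyridin‑4‑yl)ethan‑1‑one (1.5–2 equiv, added slowly); 21 5‑(benzyloxy)‑4‑methoxy‑2‑methyl‑1‑[(methylsulfanyl)ethynyl]naphthalene
Product: 26 7‑[5‑(benzyloxy)‑4‑methoxy‑2‑methylnaphthalen‑1‑yl]‑1,3‑dimethyl‑6‑(methylsulfanyl)isoquinolin‑8‑ol, via pyridyl ketene 22 (not isolated), via cyclobutenone 23 (not isolated), via dienylketene 24 (not isolated), via cyclohexadienone 25 (not isolated)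
Conditions: hν (365–405 nm LED), ClCH2CH2Cl, rt; then 80 °C
Reagents that add atoms: none
Why: Light drives the photochemical Wolff rearrangement of 3 to pyridin‑4‑yl ketene 22, whose electrophilic carbonyl carbon is attacked by the naphthyl‑bearing alkyne carbon of 21 (the carbon beta to sulfur) in a (2+2) cycloaddition that closes the four‑membered ring of cyclobutenone 23 and forms C7–C8 and C5–C6. On heating, 23 opens reversibly in a four‑electron electrocyclic step to dienylketene 24, and the isomer with the pyridyl group cis to the ketene closes the six‑membered carbocycle by a six‑electron disrotatory electrocyclisation onto a pyridine ortho carbon (C8–C8a), giving dienone 25, which tautomerises to phenol 26. This is the Danheiser benzannulation in its diazo ketone form, established for aryl and heteroaryl diazo ketones and for alkynyl thioethers. The one selectivity needed is the orientation of the (2+2) step, and the sulfur lone pair should secure it by making the carbon remote from sulfur the nucleophile, so that the naphthalene ends at C7 next to the hydroxyl and sulfur at C6. The ring closure has no choice to make because the two ortho carbons of the 2,6‑dimethylpyridin‑4‑yl group are equivalent, and the flanking methyl groups should keep the nitrogen from adding to the ketene. No stereocentre is formed, and the C7–C1' axis, which appears only on aromatisation, would be obtained as the racemate.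

Step 11
Reactants: 26 7‑[5‑(benzyloxy)‑4‑methoxy‑2‑methylnaphthalen‑1‑yl]‑1,3‑dimethyl‑6‑(methylsulfanyl)isoquinolin‑8‑ol
Product: 27 7‑[5‑(benzyloxy)‑4‑methoxy‑2‑methylnaphthalen‑1‑yl]‑1,3‑dimethylisoquinolin‑8‑ol
Conditions: Raney Ni (W‑2), EtOH, rt → 50 °C
Reagents that add atoms: none
Why: Raney nickel hydrogenolysis of the aryl carbon–sulfur bond (reductive desulfurisation) should replace the methylsulfanyl group by hydrogen without touching the heteroarene at this temperature, and any concurrent loss of the benzyl group would be harmless.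

Step 12
Reactants: 27 7‑[5‑(benzyloxy)‑4‑methoxy‑2‑methylnaphthalen‑1‑yl]‑1,3‑dimethylisoquinolin‑8‑ol
Product: 28 ent‑dioncophylleine A, 7‑(5‑hydroxy‑4‑methoxy‑2‑methylnaphthalen‑1‑yl)‑1,3‑dimethylisoquinolin‑8‑ol
Conditions: H2 (1 atm), Pd/C, EtOAc–MeOH, rt
Reagents that add atoms: none
Why: Catalytic hydrogenolysis of the benzyl aryl ether over palladium on carbon should free the naphthol under conditions too mild to reduce the isoquinoline or the naphthalene.

**Compound list**

1 | 2,6‑dimethylpyridine‑4‑carboxylic acid | Cc1cc(C(=O)O)cc(C)n1 | starting material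
2 | 2,6‑dimethylpyridine‑4‑carbonyl chloride hydrochloride (not isolated) | Cc1cc(C(=O)Cl)cc(C)n1.Cl | intermediate
3 | 2‑diazo‑1‑(2,6‑dimethylpyridin‑4‑yl)ethan‑1‑one | Cc1cc(C(=O)C=[N+]=[N-])cc(C)n1 | intermediate
4 | 3‑(benzyloxy)phenol | Oc1cccc(OCc2ccccc2)c1 | starting material
5 | 3‑(benzyloxy)phenyl N‑(propan‑2‑yl)carbamate | CC(C)NC(=O)Oc1cccc(OCc2ccccc2)c1 | intermediate
6 | 3‑(benzyloxy)phenyl N‑(tert‑butyldimethylsilyl)‑N‑(propan‑2‑yl)carbamate (not isolated) | CC(C)N(C(=O)Oc1cccc(OCc2ccccc2)c1)[Si](C)(C)C(C)(C)C | intermediate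
7 | 2‑lithio derivative of 6, lithium on the carbon between the two oxygen substituents (not isolated) | [Li]c1c(OCc2ccccc2)cccc1OC(=O)N(C(C)C)[Si](C)(C)C(C)(C)C | intermediate
8 | 3‑(benzyloxy)‑2‑(trimethylsilyl)phenyl N‑(tert‑butyldimethylsilyl)‑N‑(propan‑2‑yl)carbamate (not isolated) | CC(C)N(C(=O)Oc1cccc(OCc2ccccc2)c1[Si](C)(C)C)[Si](C)(C)C(C)(C)C | intermediate
9 | 3‑(benzyloxy)‑2‑(trimethylsilyl)phenyl N‑(propan‑2‑yl)carbamate | CC(C)NC(=O)Oc1cccc(OCc2ccccc2)c1[Si](C)(C)C | intermediate
10 | 3‑(benzyloxy)‑2‑(trimethylsilyl)phenol (not isolated) | C[Si](C)(C)c1c(O)cccc1OCc1ccccc1 | intermediate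
11 | 3‑(benzyloxy)‑2‑(trimethylsilyl)phenyl trifluoromethanesulfonate | C[Si](C)(C)c1c(OCc2ccccc2)cccc1OS(=O)(=O)C(F)(F)F | intermediate
12 | acetylacetone (pentane‑2,4‑dione) | CC(=O)CC(C)=O | starting material
13 | 3‑(benzyloxy)benzyne (not isolated) | C1(OCc2ccccc2)=CC=CC#C1 | intermediate
14 | 1‑[2‑acetyl‑3‑(benzyloxy)phenyl]propan‑2‑one (not isolated) | CC(=O)Cc1cccc(OCc2ccccc2)c1C(C)=O | intermediate
15 | 8‑(benzyloxy)‑3‑methylnaphthalen‑1‑ol | Cc1cc(O)c2c(OCc3ccccc3)cccc2c1 | intermediate
16 | 8‑(benzyloxy)‑1‑methoxy‑3‑methylnaphthalene | COc1cc(C)cc2cccc(OCc3ccccc3)c12 | intermediate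
17 | 5‑(benzyloxy)‑1‑bromo‑4‑methoxy‑2‑methylnaphthalene | COc1cc(C)c(Br)c2cccc(OCc3ccccc3)c12 | intermediate
18 | ethynyltrimethylsilane | C#C[Si](C)(C)C | starting material
19 | {[5‑(benzyloxy)‑4‑methoxy‑2‑methylnaphthalen‑1‑yl]ethynyl}trimethylsilane | COc1cc(C)c(C#C[Si](C)(C)C)c2cccc(OCc3ccccc3)c12 | intermediate
20 | lithium [5‑(benzyloxy)‑4‑methoxy‑2‑methylnaphthalen‑1‑yl]acetylide (not isolated) | [Li]C#Cc1c(C)cc(OC)c2c(OCc3ccccc3)cccc12 | intermediate
21 | 5‑(benzyloxy)‑4‑methoxy‑2‑methyl‑1‑[(methylsulfanyl)ethynyl]naphthalene | CSC#Cc1c(C)cc(OC)c2c(OCc3ccccc3)cccc12 | intermediate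
22 | 2‑(2,6‑dimethylpyridin‑4‑yl)ethen‑1‑one, the pyridyl ketene (not isolated) | Cc1cc(C=C=O)cc(C)n1 | intermediate
23 | 2‑[5‑(benzyloxy)‑4‑methoxy‑2‑methylnaphthalen‑1‑yl]‑4‑(2,6‑dimethylpyridin‑4‑yl)‑3‑(methylsulfanyl)cyclobut‑2‑en‑1‑one, racemic (not isolated) | O=C1C(c2c(C)cc(OC)c3c(OCc4ccccc4)cccc23)=C(SC)C1c1cc(C)nc(C)c1 | intermediate
24 | 2‑[5‑(benzyloxy)‑4‑methoxy‑2‑methylnaphthalen‑1‑yl]‑4‑(2,6‑dimethylpyridin‑4‑yl)‑3‑(methylsulfanyl)buta‑1,3‑dien‑1‑one, pyridyl cis to the ketene carbon (not isolated) | O=C=C(c1c(C)cc(OC)c2c(OCc3ccccc3)cccc12)/C(SC)=C\c1cc(C)nc(C)c1 | intermediate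
25 | 7‑[5‑(benzyloxy)‑4‑methoxy‑2‑methylnaphthalen‑1‑yl]‑1,3‑dimethyl‑6‑(methylsulfanyl)‑8aH‑isoquinolin‑8‑one, racemic keto tautomer (not isolated) | O=C1C(c2c(C)cc(OC)c3c(OCc4ccccc4)cccc23)=C(SC)C=C2C=C(C)N=C(C)C21 | intermediate
26 | 7‑[5‑(benzyloxy)‑4‑methoxy‑2‑methylnaphthalen‑1‑yl]‑1,3‑dimethyl‑6‑(methylsulfanyl)isoquinolin‑8‑ol | CSc1cc2cc(C)nc(C)c2c(O)c1-c1c(C)cc(OC)c2c(OCc3ccccc3)cccc12 | intermediate
27 | 7‑[5‑(benzyloxy)‑4‑methoxy‑2‑methylnaphthalen‑1‑yl]‑1,3‑dimethylisoquinolin‑8‑ol | Cc1cc2ccc(-c3c(C)cc(OC)c4c(OCc5ccccc5)cccc34)c(O)c2c(C)n1 | intermediate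
28 | ent‑dioncophylleine A, 7‑(5‑hydroxy‑4‑methoxy‑2‑methylnaphthalen‑1‑yl)‑1,3‑dimethylisoquinolin‑8‑ol | COc1cc(C)c(-c2ccc3cc(C)nc(C)c3c2O)c2cccc(O)c12 | target

**Step count**
Total: 12 steps. Longest linear sequence: 11 steps (steps 2–12, from 3‑(benzyloxy)phenol 4).

**Steps most likely to fail**

1. Step 10 (benzannulation).
 - What may go wrong: the naphthyl chromophore of 21 competes for the light and the alkynyl sulfide is degraded, or the photogenerated ketene is lost by dimerisation or carbene side reactions before the hindered alkyne captures it.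
 - Fallback (sets out from 3 and 21, returns at 26): the same ketene 22 is generated without light. Silver‑catalysed Wolff rearrangement of 3 in aqueous dioxane (PhCO2Ag, Et3N) would give 2‑(2,6‑dimethylpyridin‑4‑yl)acetic acid F1. (COCl)2 with cat. DMF would convert it into 2‑(2,6‑dimethylpyridin‑4‑yl)acetyl chloride hydrochloride F2. Slow addition of Et3N to F2 and 21 in toluene at 80–110 °C would dehydrochlorinate F2 to 22 in the presence of the alkyne, and cyclobutenone 23 would go on thermally through 24 and 25 to 26.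

2. Step 5 (aryne acyl‑alkylation and aldol).
 - What may go wrong: the naphthoxide formed in the flask is arylated by aryne that is still being generated, the insertion stops at simple C‑ or O‑arylation without acetyl transfer, or the aldol closes through the other enolate.
 - Fallback (sets out from 5, returns at 14 and so at 15): the aryne is replaced by a cross‑coupling. Carbamate 5 is N‑silylated and lithiated as in step 3 to 7, which is quenched with N‑methoxy‑N‑methylacetamide. The resulting 2‑acetyl‑3‑(benzyloxy)phenyl N‑(tert‑butyldimethylsilyl)‑N‑(propan‑2‑yl)carbamate F3 would lose its N‑silyl group on acidic work‑up to give 2‑acetyl‑3‑(benzyloxy)phenyl N‑(propan‑2‑yl)carbamate F4. Et2NH and DBU would free 2‑acetyl‑3‑(benzyloxy)phenol F5, and Tf2O with pyridine would give 2‑acetyl‑3‑(benzyloxy)phenyl trifluoromethanesulfonate F6. Palladium‑catalysed mono‑α‑arylation of acetone ([Pd(cinnamyl)Cl]2, Mor‑DalPhos, Cs2CO3, acetone, 90 °C) should then deliver diketone 14, which would close to 15 under the basic conditions or on treatment with KOH in MeOH.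

3. Step 7 (bromination).
 - What may go wrong: attack also occurs para to the benzyloxy group on the other ring, or twice, giving isomers that are hard to separate.
 - Fallback (sets out from 11 and 12, returns at 20 and so at 21): the side chain is placed by construction instead of by substitution. Acetylacetone 12 is C‑alkylated with ethyl bromoacetate (K2CO3, acetone, reflux) to ethyl 3‑acetyl‑4‑oxopentanoate F7. Under the conditions of step 5, aryne 13 from 11 would insert into F7 to give ethyl 3‑[2‑acetyl‑3‑(benzyloxy)phenyl]‑4‑oxopentanoate F8, which would close to ethyl 2‑[5‑(benzyloxy)‑4‑hydroxy‑2‑methylnaphthalen‑1‑yl]acetate F9, with the two‑carbon chain fixed next to the methyl group. MeI and K2CO3 would give ethyl 2‑[5‑(benzyloxy)‑4‑methoxy‑2‑methylnaphthalen‑1‑yl]acetate F10, and i‑Bu2AlH at −78 °C would give 2‑[5‑(benzyloxy)‑4‑methoxy‑2‑methylnaphthalen‑1‑yl]acetaldehyde F11. C4F9SO2F with the phosphazene base P2‑Et in DMF would convert F11 through 2‑[5‑(benzyloxy)‑4‑methoxy‑2‑methylnaphthalen‑1‑yl]ethenyl nonafluorobutanesulfonate F12 into 5‑(benzyloxy)‑1‑ethynyl‑4‑methoxy‑2‑methylnaphthalene F13 by elimination. n‑BuLi would then give acetylide 20, which is sulfenylated as in step 9 to 21.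

**Further compounds**

F1 | step 10 | 2‑(2,6‑dimethylpyridin‑4‑yl)acetic acid | Cc1cc(CC(=O)O)cc(C)n1
F2 | step 10 | 2‑(2,6‑dimethylpyridin‑4‑yl)acetyl chloride hydrochloride | Cc1cc(CC(=O)Cl)cc(C)n1.Cl
F3 | step 5 | 2‑acetyl‑3‑(benzyloxy)phenyl N‑(tert‑butyldimethylsilyl)‑N‑(propan‑2‑yl)carbamate | CC(C)N(C(=O)Oc1cccc(OCc2ccccc2)c1C(C)=O)[Si](C)(C)C(C)(C)C
F4 | step 5 | 2‑acetyl‑3‑(benzyloxy)phenyl N‑(propan‑2‑yl)carbamate | CC(C)NC(=O)Oc1cccc(OCc2ccccc2)c1C(C)=O
F5 | step 5 | 2‑acetyl‑3‑(benzyloxy)phenol | CC(=O)c1c(O)cccc1OCc1ccccc1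
F6 | step 5 | 2‑acetyl‑3‑(benzyloxy)phenyl trifluoromethanesulfonate | CC(=O)c1c(OCc2ccccc2)cccc1OS(=O)(=O)C(F)(F)F
F7 | step 7 | ethyl 3‑acetyl‑4‑oxopentanoate | CCOC(=O)CC(C(C)=O)C(C)=O
F8 | step 7 | ethyl 3‑[2‑acetyl‑3‑(benzyloxy)phenyl]‑4‑oxopentanoate | CCOC(=O)CC(C(C)=O)c1cccc(OCc2ccccc2)c1C(C)=O
F9 | step 7 | ethyl 2‑[5‑(benzyloxy)‑4‑hydroxy‑2‑methylnaphthalen‑1‑yl]acetate | CCOC(=O)Cc1c(C)cc(O)c2c(OCc3ccccc3)cccc12
F10 | step 7 | ethyl 2‑[5‑(benzyloxy)‑4‑methoxy‑2‑methylnaphthalen‑1‑yl]acetate | CCOC(=O)Cc1c(C)cc(OC)c2c(OCc3ccccc3)cccc12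
F11 | step 7 | 2‑[5‑(benzyloxy)‑4‑methoxy‑2‑methylnaphthalen‑1‑yl]acetaldehyde | O=CCc1c(C)cc(OC)c2c(OCc3ccccc3)cccc12
F12 | step 7 | 2‑[5‑(benzyloxy)‑4‑methoxy‑2‑methylnaphthalen‑1‑yl]ethenyl nonafluorobutanesulfonate (E/Z mixture) | O=S(=O)(OC=Cc1c(C)cc(OC)c2c(OCc3ccccc3)cccc12)C(F)(F)C(F)(F)C(F)(F)C(F)(F)F
F13 | step 7 | 5‑(benzyloxy)‑1‑ethynyl‑4‑methoxy‑2‑methylnaphthalene | C#Cc1c(C)cc(OC)c2c(OCc3ccccc3)cccc12
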